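The data are calculated on assumed constants.

The single product is what the flask should mostly hold, and what it costs is partner.

all flasks: partner 1.89 M

| run | substrate | remark | time |
|---|---|---|---|
| spring | 1.2 M | run made earlier |  |
| summer | 2.7 M | run made earlier |  |
| flask | 1.8 M |  | 5.0 d |

- spring (time / d: substrate / %, single product / %): 0.250: 7.8, 76.8; 0.417: 5.9, 77.1; 0.833: 5.1, 77.8; 1.67: 4.8, 80.3; 3.00: 4.2, 78.1
- summer (time / d: substrate / %, single product / %): 0.625: 42.1, 58.1; 1.25: 40.2, 56.0; 1.67: 40.9, 58.7; 2.50: 39.1, 56.7; 3.00: 41.3, 54.7

(readings scatter by 1 percentage point)

- substrate at 5.0 d, in percent of the substrate charged
- single product at 5.0 d, in percent of the substrate charged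
- double product at 5.0 d, in percent of the substrate charged

1. I count delivered partner: one per single product, two per double product, with double product as the remainder of the balance. The lost share is the part of the partner charge not delivered.
2. Spring stands flat from 0.833 d, so I average from there, and I average the summer readings too. Spring delivers 1.34 M and summer 1.67 M. The lost shares are 29.0 % and 11.8 %, and double product reads 16.6 % and 2.44 %.
3. The flask's substrate charge lies between those charges, so I bracket its substrate left with the summer and spring values, as an estimate: 9.86 % and 42.0 %.
4. To tighten this: 1.80 M is the geometric mean of the two charges, so I take geometric means. That gives 18.5 % as the lost share, and double product 6.36 %, the small correction.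
5. Substrate left is one minus delivered per substrate, plus double product. I commit to substrate 20.8 % and single product 72.8 %.

The forecast says 17 %, 76 % and 7 %, adding “The uncertainty is mainly in the model.” Its substrate sits inside my bracket and is lower than mine.

The flask gives 19.8 %, 73.3 % and 6.91 %.

    substrate + partner → single product + released group (k = 0.900 /M/h)
    partner + single product → double product + released group (k = 0.0800 /M/h)
    2 partner → homo dimer (k = 0.0320 /M/h)
    partner → decomposed reagent (k = 0.130 /h)

In the flask, partner, the limiting reagent, stands at 0 % by 2.50 d, and the lost share is 17.0 % against my 18.5 %. Waiting ten times as long leaves the flask's single product where it stands. The neighbouring flask has 0.47 M of partner, so it holds 3.83 substrate per partner against summer's 1.43. I put its lost share between zero and summer's 11.8 % and neglect double product, which places substrate left between 73.9 % and 77.0 %. It gives substrate 76.6 %, single product 23.2 % and double product 0.288 %, with a lost share of 9.12 %.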